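The pyranone (ring C) is cut at C4–C4a and O1–C8a. Ring A then comes from 2,3-dimethoxycyclohex-2-en-1-one: its C6, C1, C2 and C3 become C4a, C8a (bearing O1), C8 and C7 (both OMe), the contiguous tetrasubstituted edge of ring A that the key step exploits. In a single operation the aroylketene generated by heating an aroyl Meldrum's acid adds through its O=C–C=C unit across the C8a=C4a silyl enol ether of a cross-conjugated dienol ether. Loss of silanol completes ring C with the aryl group (ring B) at C2. Dehydrogenation of C5–C6 and debenzylation then deliver the flavone.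

Key step: step 6

Remark on the chemistry: the dienol ether is carried as its tert-butyldimethylsilyl ether and the aroyl Meldrum's acid is added slowly to a hot excess of it, because that enolic acid would protodesilylate a trimethylsilyl enol ether before it fragments. The target is achiral, so no stereocentre has to be set.

Step 1
Reactants: 1 cyclohexane-1,3-dione
Product: 2 2-diazocyclohexane-1,3-dione
Conditions: p-ABSA, Et3N, MeCN, 0 °C to rt
Reagents that add atoms: 4-acetamidobenzenesulfonyl azide (p-ABSA), CC(=O)Nc1ccc(cc1)S(=O)(=O)N=[N+]=[N-]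
Why: Regitz diazo transfer to the doubly activated C2 methylene of a cyclic 1,3-dione is standard, the enolate attacking the terminal azide nitrogen and the triazene collapsing to the diazo dione and the sulfonamide.

Step 2
Reactants: 2 2-diazocyclohexane-1,3-dione
Product: 4 2,3-dimethoxycyclohex-2-en-1-one, via 2-methoxycyclohexane-1,3-dione 3 (not isolated)
Conditions: Rh2(OAc)4 (1 mol %), MeOH, 60 °C; then HC(OMe)3, TsOH (cat.), reflux
Reagents that add atoms: methanol, CO; trimethyl orthoformate, COC(OC)OC
Why: Rhodium-carbenoid O–H insertion of the acceptor/acceptor diazo dione into solvent methanol should give the enolized 2-methoxy dione 3, and acid-catalysed enol ether formation then O-methylates it to a single product because 3 is symmetric.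

Step 3
Reactants: 4 2,3-dimethoxycyclohex-2-en-1-one
Product: 6 tert-butyl[(5,6-dimethoxycyclohexa-1,5-dien-1-yl)oxy]dimethylsilane, via lithium dienolate 5 (not isolated)
Conditions: LDA, THF, −78 °C; then TBSCl, DMPU, −78 °C to rt; non-aqueous isolation
Reagents that add atoms: tert-butyldimethylsilyl chloride (TBSCl), CC(C)(C)[Si](C)(C)Cl
Why: Kinetic deprotonation of a 3-alkoxy enone with LDA occurs at the alpha' carbon C6 (the regiochemistry of the Stork–Danheiser alkylation) and not at the gamma carbon C4, and O-silylation of the lithium dienolate gives the cross-conjugated silyl dienol ether.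

Step 4
Reactants: 7 3-hydroxy-4,5-dimethoxybenzoic acid
Product: 9 3-(benzyloxy)-4,5-dimethoxybenzoic acid, via benzyl 3-(benzyloxy)-4,5-dimethoxybenzoate 8 (not isolated)
Conditions: BnBr, K2CO3, DMF, 60 °C; then NaOH, MeOH–H2O, 60 °C; HCl work-up
Reagents that add atoms: benzyl bromide, BrCc1ccccc1
Why: Williamson benzylation with excess benzyl bromide alkylates the phenoxide and the carboxylate, and ester saponification in the same pot releases the acid while the aryl benzyl ether is inert to hydroxide.

Step 5
Reactants: 9 3-(benzyloxy)-4,5-dimethoxybenzoic acid; 10 Meldrum's acid (2,2-dimethyl-1,3-dioxane-4,6-dione)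
Product: 11 5-{[3-(benzyloxy)-4,5-dimethoxyphenyl](hydroxy)methylidene}-2,2-dimethyl-1,3-dioxane-4,6-dione
Conditions: DCC, DMAP, CH2Cl2, 0 °C to rt; cold aq. KHSO4 wash
Reagents that add atoms: none
Why: Carbodiimide/DMAP C-acylation of Meldrum's acid (Steglich-type activation through the acylpyridinium ion) is the standard entry to acyl Meldrum's acids, which are obtained in their stable enol form after an acidic wash.

Step 6
Reactants: 11 5-{[3-(benzyloxy)-4,5-dimethoxyphenyl](hydroxy)methylidene}-2,2-dimethyl-1,3-dioxane-4,6-dione; 6 tert-butyl[(5,6-dimethoxycyclohexa-1,5-dien-1-yl)oxy]dimethylsilane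
Product: 14 2-[3-(benzyloxy)-4,5-dimethoxyphenyl]-7,8-dimethoxy-5,6-dihydro-4H-chromen-4-one, via aroylketene 12 (not isolated), via silyloxy cycloadduct 13 (not isolated)
Conditions: slow addition of 11 to 6 (2 equiv), PhMe, 110 °C; then CSA (cat., anhydrous), rt
Reagents that add atoms: none
Why: Proposed new method: heating 11 expels acetone and CO2 in a retro-[4+2] fragmentation to give aroylketene 12, whose O=C–C=C unit reacts as an electron-poor oxa-diene with the electron-rich C8a=C4a enol ether bond of 6, the ketene carbon bonding to C4a (C4–C4a) and the aroyl oxygen to C8a (O1–C8a) to give 13, which then loses tert-butyldimethylsilanol across C8a–C4a, spontaneously or under the camphorsulfonic acid, because H4a is alpha to the new C4 ketone and the C8a cation is an allyl-stabilized oxocarbenium ion. The closest known reaction type is the inverse-electron-demand hetero-Diels–Alder addition of acylketenes, generated from acyl Meldrum's acids or dioxinones, to alkyl enol ethers, followed by elimination of alcohol to a 4-pyranone; the cross-conjugated silyl dienol ether as 2π partner is the untested element. Ring C is closed by an intermolecular [4+2] cycloaddition, concerted or stepwise through C-acylation at C4a and 6-membered O-closure onto C8a, and a silyl-transfer shunt to the open 1,3,5-triketone would be cyclodehydrated to the same 14 by the acid. The two stereocentres of racemic 13 (C4a and C8a) are erased by the elimination, so no stereocontrol is needed. The step needs periselectivity (12 as 4π oxa-diene, not the cyclohexadiene of 6 as diene) and site and regioselectivity, which the substrate secures through its unsubstituted C4a terminus, activated by the C8a silyloxy group and vinylogously by the C7 methoxy group, whereas C7=C8 is tetrasubstituted and hindered. Slow addition of the acidic 11 to hot excess 6 keeps both the enolic acid and the ketene dilute, which should suppress protodesilylation of 6 and dimerization of 12.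

Step 7
Reactants: 14 2-[3-(benzyloxy)-4,5-dimethoxyphenyl]-7,8-dimethoxy-5,6-dihydro-4H-chromen-4-one
Product: 15 2-[3-(benzyloxy)-4,5-dimethoxyphenyl]-7,8-dimethoxy-4H-chromen-4-one
Conditions: DDQ (1.1 equiv), 1,4-dioxane, 60 °C
Reagents that add atoms: none
Why: Quinone dehydrogenation with DDQ abstracts hydride from C6, allylic to the C7=C8 bis-enol ether, and then a proton from C5, driven by aromatization of ring A, while the aryl benzyl ether should not be attacked at this temperature.

Step 8
Reactants: 15 2-[3-(benzyloxy)-4,5-dimethoxyphenyl]-7,8-dimethoxy-4H-chromen-4-one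
Product: 16 3'-hydroxy-4',5',7,8-tetramethoxyflavone [2-(3-hydroxy-4,5-dimethoxyphenyl)-7,8-dimethoxy-4H-chromen-4-one]
Conditions: H2 (1 atm), Pd/C, EtOAc–MeOH, rt
Reagents that add atoms: none
Why: Catalytic hydrogenolysis of an aryl benzyl ether over Pd/C at ambient pressure is faster than reduction of the C2=C3 bond of a flavone, so stopping at one equivalent of hydrogen should leave ring C intact.

Compound list
1 | cyclohexane-1,3-dione | O=C1CCCC(=O)C1 | starting material
2 | 2-diazocyclohexane-1,3-dione | [N-]=[N+]=C1C(=O)CCCC1=O | intermediate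
3 | 2-methoxycyclohexane-1,3-dione (mainly its enol; not isolated) | COC1C(=O)CCCC1=O | intermediate
4 | 2,3-dimethoxycyclohex-2-en-1-one | COC1=C(OC)C(=O)CCC1 | intermediate
5 | lithium 5,6-dimethoxycyclohexa-1,5-dien-1-olate (not isolated) | [Li+].[O-]C1=CCCC(OC)=C1OC | intermediate
6 | tert-butyl[(5,6-dimethoxycyclohexa-1,5-dien-1-yl)oxy]dimethylsilane | COC1=C(OC)C(O[Si](C)(C)C(C)(C)C)=CCC1 | intermediate
7 | 3-hydroxy-4,5-dimethoxybenzoic acid | COc1cc(C(=O)O)cc(O)c1OC | starting material
8 | benzyl 3-(benzyloxy)-4,5-dimethoxybenzoate (not isolated) | COc1cc(C(=O)OCc2ccccc2)cc(OCc2ccccc2)c1OC | intermediate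
9 | 3-(benzyloxy)-4,5-dimethoxybenzoic acid | COc1cc(C(=O)O)cc(OCc2ccccc2)c1OC | intermediate
10 | Meldrum's acid (2,2-dimethyl-1,3-dioxane-4,6-dione) | CC1(C)OC(=O)CC(=O)O1 | starting material
11 | 5-{[3-(benzyloxy)-4,5-dimethoxyphenyl](hydroxy)methylidene}-2,2-dimethyl-1,3-dioxane-4,6-dione | COc1cc(C(O)=C2C(=O)OC(C)(C)OC2=O)cc(OCc2ccccc2)c1OC | intermediate
12 | 3-[3-(benzyloxy)-4,5-dimethoxyphenyl]-3-oxoprop-1-en-1-one (aroylketene; not isolated) | COc1cc(C(=O)C=C=O)cc(OCc2ccccc2)c1OC | intermediate
13 | cis-2-[3-(benzyloxy)-4,5-dimethoxyphenyl]-8a-[(tert-butyldimethylsilyl)oxy]-7,8-dimethoxy-4a,5,6,8a-tetrahydro-4H-chromen-4-one (racemic, one enantiomer drawn, silyloxy group and H4a on the same face; not isolated) | COC1=C(OC)[C@@]2(O[Si](C)(C)C(C)(C)C)OC(c3cc(OC)c(OC)c(OCc4ccccc4)c3)=CC(=O)[C@H]2CC1 | intermediate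
14 | 2-[3-(benzyloxy)-4,5-dimethoxyphenyl]-7,8-dimethoxy-5,6-dihydro-4H-chromen-4-one | COC1=C(OC)C2=C(CC1)C(=O)C=C(c1cc(OC)c(OC)c(OCc3ccccc3)c1)O2 | intermediate
15 | 2-[3-(benzyloxy)-4,5-dimethoxyphenyl]-7,8-dimethoxy-4H-chromen-4-one | COc1cc(-c2cc(=O)c3ccc(OC)c(OC)c3o2)cc(OCc2ccccc2)c1OC | intermediate
16 | 3'-hydroxy-4',5',7,8-tetramethoxyflavone | COc1cc(-c2cc(=O)c3ccc(OC)c(OC)c3o2)cc(O)c1OC | target

Total step count: 8. Longest linear sequence: 6 steps (steps 1, 2, 3, 6, 7, 8, from 1 to 16).

Steps most likely to fail

1. Step 6 (the step with the proposed method). Ring C may not form because 6 is protodesilylated by the enolic acid 11 before 11 fragments, because ketene 12 dimerizes, or because 12 engages the cyclohexadiene of 6 in another periselective mode. The fallback is the known Baker–Venkataraman flavone synthesis; it sets out from 9 and returns at 15. Acid 9 is esterified with commercial 1-(2-hydroxy-3,4-dimethoxyphenyl)ethan-1-one (CC(=O)c1ccc(OC)c(OC)c1O; EDC·HCl, DMAP, CH2Cl2) to give 6-acetyl-2,3-dimethoxyphenyl 3-(benzyloxy)-4,5-dimethoxybenzoate F1. KOH in pyridine at 50 °C should bring about the O-to-C acyl shift to 1-[3-(benzyloxy)-4,5-dimethoxyphenyl]-3-(2-hydroxy-3,4-dimethoxyphenyl)propane-1,3-dione F2. TsOH in toluene at 80 °C cyclodehydrates F2 to 15, which enters step 8; steps 1–3, 5 and 7 are then not needed.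

2. Step 3. Deprotonation at the gamma carbon C4 may compete with C6, C-silylation may intrude, or the silyl group may be lost by hydrolysis while the electron-rich dienol ether is isolated. The fallback avoids any silyl enol ether; it sets out from 4 and returns at 14. The lithium dienolate 5 (LDA, 2 equiv, THF, −78 °C) is C-acetylated with 1-acetyl-1H-benzotriazole to 6-acetyl-2,3-dimethoxycyclohex-2-en-1-one F3. The dianion of F3 (LDA, THF, −78 to 0 °C) is aroylated at its terminal methyl carbon by benzyl ester 8 (isolated by leaving out the saponification of step 4) to the triketone 1-[3-(benzyloxy)-4,5-dimethoxyphenyl]-3-(3,4-dimethoxy-2-oxocyclohex-3-en-1-yl)propane-1,3-dione F4. Anhydrous TFA in CH2Cl2 should cyclodehydrate F4 to 14 (the classical 1,3,5-triketone route to 4-pyranones), which continues with step 7.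

3. Step 5. C-acylation of Meldrum's acid by the electron-rich aromatic acid may be slow, the O-acylisourea may rearrange to the N-acylurea, and 11 may fragment prematurely during work-up. The fallback sets out from 9 and returns at ketene 12 inside step 6. Acid 9 is activated with 1,1'-carbonyldiimidazole and treated with Mg(O2CCH2CO2tBu)2 in THF (Masamune–Brooks chain extension) to give tert-butyl 3-[3-(benzyloxy)-4,5-dimethoxyphenyl]-3-oxopropanoate F5. Heating F5 with 6 in xylene at about 140 °C, with removal of tert-butanol, should release the same aroylketene 12 from a neutral precursor, and the sequence continues as in step 6 to 14.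

Further compounds
F1 | step 6 | 6-acetyl-2,3-dimethoxyphenyl 3-(benzyloxy)-4,5-dimethoxybenzoate | COc1cc(C(=O)Oc2c(C(C)=O)ccc(OC)c2OC)cc(OCc2ccccc2)c1OC
F2 | step 6 | 1-[3-(benzyloxy)-4,5-dimethoxyphenyl]-3-(2-hydroxy-3,4-dimethoxyphenyl)propane-1,3-dione | COc1cc(C(=O)CC(=O)c2ccc(OC)c(OC)c2O)cc(OCc2ccccc2)c1OC
F3 | step 3 | 6-acetyl-2,3-dimethoxycyclohex-2-en-1-one | CC(=O)C1CCC(OC)=C(OC)C1=O
F4 | step 3 | 1-[3-(benzyloxy)-4,5-dimethoxyphenyl]-3-(3,4-dimethoxy-2-oxocyclohex-3-en-1-yl)propane-1,3-dione | COC1=C(OC)C(=O)C(CC1)C(=O)CC(=O)c1cc(OC)c(OC)c(OCc2ccccc2)c1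
F5 | step 5 | tert-butyl 3-[3-(benzyloxy)-4,5-dimethoxyphenyl]-3-oxopropanoate | COc1cc(C(=O)CC(=O)OC(C)(C)C)cc(OCc2ccccc2)c1OC
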